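Everything rests on cutting the C4–C5 bond of ring A, which joins the methyl-bearing C4 to the quaternary C5. This pairing is the feature exploited. C4 and its methyl carbon C15 are traced back to a vinyl group. C5 is traced back to the β-carbon of a ring B 3-methylcyclohexenone whose α-carbon C10 carries the tether. In one operation an iron hydride turns the vinyl group into the C4 radical, which closes ring A on C5 and sets C4, C5 and C10 from the single C3 silyl ether stereocentre. The precursor is an enantiopure 2-(3-silyloxypent-4-enyl)-3-methylcyclohexenone. Afterwards the C9 carbonyl guides isopropenyl to C7 and is shifted to C8, C9 is hydroxylated from the α face, and both esters follow.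

Key step: step 7

Numbering and descriptors: eremophilane numbering is used (ring A = C1–C5 and C10; ring B = C5–C10; C14 on C5, C15 on C4, C11–C13 isopropenyl). β is the face of C14 and α is the opposite face. The target is a trans-decalin with C14 axial and every other substituent equatorial: 3α-O, 4β-Me, 7α-isopropenyl, 9α-O, 10α-H, that is 3R,4R,5R,7S,9S,10R.

Design remark: C14 is syn-axial to the β face of C9, so a hydride would reach a C9 ketone from the α face and leave the axial 9β-alcohol. The C9–O bond is therefore made by delivering oxygen, not hydrogen, from the α face, after the carbonyl group has been moved from C9 to C8.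

Assumption: the empirical face rule of the Sharpless kinetic resolution holds for 8, so L-(+)-tartrate consumes the S alcohol.

Step 1
Reactants: 1 3-methylcyclohex-2-en-1-one
Product: 2 2-iodo-3-methylcyclohex-2-en-1-one
Conditions: I2 (2 equiv), pyridine–CH2Cl2 1:1, rt, dark
Reagents that add atoms: iodine, [I][I]
Why: Enone α-iodination with I2/pyridine substitutes the only vinylic C–H, the future C10, and provides the handle for cross-coupling.

Step 2
Reactants: 2 2-iodo-3-methylcyclohex-2-en-1-one; 3 acrolein diethyl acetal (3,3-diethoxyprop-1-ene)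
Product: 5 2-(3,3-diethoxypropyl)-3-methylcyclohex-2-en-1-one, via B-(3,3-diethoxypropyl)-9-BBN 4 (not isolated)
Conditions: 3, 9-BBN-H, THF, 0 °C → rt; then 2, PdCl2(dppf) (5 mol %), Ph3As, Cs2CO3, DMF–H2O, rt
Reagents that add atoms: 9-BBN-H, [H]B1C2CCCC1CCC2 (stays only in intermediate 4)
Why: Anti-Markovnikov hydroboration of the protected acrolein followed by B-alkyl Suzuki–Miyaura coupling with the α-iodoenone forms the C1–C10 bond under mild base without touching the enone.

Step 3
Reactants: 5 2-(3,3-diethoxypropyl)-3-methylcyclohex-2-en-1-one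
Product: 6 3-(2-methyl-6-oxocyclohex-1-en-1-yl)propanal
Conditions: TsOH·H2O (cat.), acetone–H2O, rt
Reagents that add atoms: water, O
Why: Acid-catalysed acetal hydrolysis frees the C3 aldehyde while the tetrasubstituted enone is inert to dilute acid.

Step 4
Reactants: 6 3-(2-methyl-6-oxocyclohex-1-en-1-yl)propanal; 7 vinylmagnesium bromide
Product: 8 rac-2-(3-hydroxypent-4-en-1-yl)-3-methylcyclohex-2-en-1-one
Conditions: 7 (1.05 equiv), THF, −78 °C; sat. aq NH4Cl
Reagents that add atoms: none
Why: Grignard 1,2-addition at low temperature is chemoselective for the aldehyde over the hindered conjugated ketone and creates C3 as a racemate that the next step resolves.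

Step 5
Reactants: 8 rac-2-(3-hydroxypent-4-en-1-yl)-3-methylcyclohex-2-en-1-one
Product: 9 (R)-2-(3-hydroxypent-4-en-1-yl)-3-methylcyclohex-2-en-1-one
Conditions: Ti(OiPr)4 (0.2 equiv), L-(+)-diisopropyl tartrate (0.25 equiv), t-BuOOH (0.6 equiv), 4 Å MS, CH2Cl2, −20 °C, stopped just past half conversion
Reagents that add atoms: none
Why: In this Sharpless kinetic resolution L-(+)-tartrate should epoxidise the S allylic alcohol much faster, so the R alcohol (C3) should remain enantiopure, and the electron-poor enone alkene does not react.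

Step 6
Reactants: 9 (R)-2-(3-hydroxypent-4-en-1-yl)-3-methylcyclohex-2-en-1-one
Product: 10 (R)-2-[3-(tert-butyldimethylsilyloxy)pent-4-en-1-yl]-3-methylcyclohex-2-en-1-one
Conditions: TBSCl, imidazole, DMF, rt
Reagents that add atoms: tert-butyldimethylsilyl chloride, CC(C)(C)[Si](C)(C)Cl
Why: Imidazole-promoted silylation masks the C3 hydroxyl as a bulky ether that tolerates silane, amide bases, butyllithium and cuprate and is removed by fluoride at the end.

Step 7
Reactants: 10 (R)-2-[3-(tert-butyldimethylsilyloxy)pent-4-en-1-yl]-3-methylcyclohex-2-en-1-one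
Product: 11 (3R,4R,5R,10R)-3-(tert-butyldimethylsilyloxy)-4,5-dimethyl-trans-decalin-9-one (3α-OTBS 4β-Me 5β-Me 10α-H)
Conditions: Fe(acac)3 (0.3 equiv), PhSiH3 (3 equiv), EtOH–ethylene glycol 5:1, 0.02 M, 60 °C, argon
Reagents that add atoms: none
Why: Fe(acac)3 and PhSiH3 form an iron hydride that hands a hydrogen atom to the terminal carbon C15 (Markovnikov MHAT), so C15 becomes the C4 methyl group and C4 a nucleophilic secondary radical; this radical adds to the electrophilic β-carbon C5 (reductive olefin–enone coupling, an intramolecular Giese addition), and the C10 α-keto radical is reduced by divalent iron and protonated by ethanol. Ring A closes in the 6-endo-trig mode because C5 and C10 both end up in the new ring, whereas the 5-exo attack at C10 is polarity-mismatched and would leave an unstabilised tertiary radical at C5. For C5, C14 is cis to C1 on the C5=C10 bond and is therefore forced axial on ring A in the chair transition state, so the C3 silyloxy group must sit equatorial to escape a 1,3-diaxial clash with C14, which selects the enone face and ties C5 to C3. For C4, the radical should react through the rotamer with its methyl group pseudo-equatorial, away from the axial hydrogen at C2, which gives the 4β-methyl cis to C14. For C10, the enolate should take up its proton axially on the α face, anti to the neighbouring C14, giving the trans fusion, which is also the slightly lower-energy epimer at this enolisable centre. The selectivity needed is hydrogen-atom transfer to the vinyl group alone, and it is secured because the tetrasubstituted enone is a poor hydrogen-atom acceptor and no 1,1-disubstituted alkene or unsaturated ester is present yet.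

Step 8
Reactants: 11 (3R,4R,5R,10R)-3-(tert-butyldimethylsilyloxy)-4,5-dimethyl-trans-decalin-9-one
Product: 13 3α-(tert-butyldimethylsilyloxy)-4β,5β-dimethyl-trans-decal-7-en-9-one, via trimethylsilyl enol ether 12 (not isolated)
Conditions: LiN(iPr)2, THF, −78 °C; Me3SiCl; then Pd(OAc)2 (1.1 equiv), MeCN, rt
Reagents that add atoms: chlorotrimethylsilane, C[Si](C)(C)Cl (stays only in intermediate 12)
Why: Kinetic deprotonation takes the less hindered C8 methylene rather than the tertiary C10–H, and Saegusa–Ito oxidation of the silyl enol ether gives the C7=C8 enone without touching C10.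

Step 9
Reactants: 13 3α-(tert-butyldimethylsilyloxy)-4β,5β-dimethyl-trans-decal-7-en-9-one; 14 isopropenylmagnesium bromide
Product: 16 3α-(tert-butyldimethylsilyloxy)-10αH-eremophil-11-en-9-one (7α-isopropenyl), via trimethylsilyl enol ether 15 (not isolated)
Conditions: 14 (3 equiv), CuBr·SMe2 (20 mol %), Me3SiCl (3 equiv), THF, −78 → −40 °C; then 10% aq citric acid, THF, rt
Reagents that add atoms: chlorotrimethylsilane, C[Si](C)(C)Cl (stays only in intermediate 15)
Why: Copper-catalysed, Me3SiCl-accelerated conjugate addition should attack C7 from the α face, away from the axial C14 that is 1,3-related to C7, so the isopropenyl group ends equatorial (also the favoured position once C8 is a ketone), and mild acid frees the ketone.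

Step 10
Reactants: 16 3α-(tert-butyldimethylsilyloxy)-10αH-eremophil-11-en-9-one
Product: 17 tosylhydrazone of 16 at C9
Conditions: TsNHNH2 (1.2 equiv), PPTS (cat.), THF–MeOH, 40 °C
Reagents that add atoms: p-toluenesulfonyl hydrazide, Cc1ccc(cc1)S(=O)(=O)NN
Why: Hydrazone condensation turns the sulfonamide toward the less hindered C8 side as the next step requires, and C10 is thermodynamically secure because a cis fusion would force the C7 group or the ring A substituents axial.

Step 11
Reactants: 17 tosylhydrazone of 16 at C9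
Product: 20 3α-(tert-butyldimethylsilyloxy)-8-methylthio-10αH-eremophila-8,11-diene, via 8-methylthio tosylhydrazone 18 (not isolated), via C9 vinyllithium 19 (not isolated)
Conditions: n-BuLi (2.2 equiv), TMEDA, THF, −50 °C; MeSSMe (1.1 equiv); n-BuLi (2 equiv), −50 °C → rt; H2O
Reagents that add atoms: dimethyl disulfide, CSSC; n-butyllithium, CCCC[Li] (lithium only in intermediate 19)
Why: This is the known 1,2-carbonyl transposition by a Shapiro reaction with interposed sulfenylation, in which the hydrazone dianion formed at C8 is sulfenylated, a further metalation at C8 triggers loss of sulfinate and N2, and protonation at C9 leaves sulfur on C8 and hydrogen on C9.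

Step 12
Reactants: 20 3α-(tert-butyldimethylsilyloxy)-8-methylthio-10αH-eremophila-8,11-diene
Product: 21 3α-(tert-butyldimethylsilyloxy)-10αH-eremophil-11-en-8-one (7α-isopropenyl)
Conditions: HgCl2 (2 equiv), CaCO3, MeCN–H2O 4:1, 50 °C
Reagents that add atoms: water, O
Why: Thiophilic HgCl2-assisted hydrolysis of the vinyl sulfide, a masked ketone, unveils the C8 carbonyl in a buffered medium that should spare the silyl ether and the isopropenyl group, and C7, now enolisable, rests in its favoured equatorial α orientation.

Step 13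
Reactants: 21 3α-(tert-butyldimethylsilyloxy)-10αH-eremophil-11-en-8-one
Product: 22 3α-(tert-butyldimethylsilyloxy)-9α-hydroxy-10αH-eremophil-11-en-8-one
Conditions: NaN(SiMe3)2 (1.1 equiv), THF, −78 °C; 2-(phenylsulfonyl)-3-phenyloxaziridine (1.3 equiv), −78 °C; sat. aq NH4Cl
Reagents that add atoms: 2-(phenylsulfonyl)-3-phenyloxaziridine, O=S(=O)(N1OC1c1ccccc1)c1ccccc1
Why: Kinetic enolisation of a 2-substituted cyclohexanone takes the C9 methylene rather than the tertiary C7–H, and Davis oxidation should deliver oxygen to the α face because C14 is syn-axial to the β face of C9, giving the equatorial 9α-alcohol (kinetic and thermodynamic epimer) while the oxaziridine ignores the isopropenyl alkene.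

Step 14
Reactants: 22 3α-(tert-butyldimethylsilyloxy)-9α-hydroxy-10αH-eremophil-11-en-8-one; 23 tigloyl chloride ((E)-2-methylbut-2-enoyl chloride)
Product: 24 3α-(tert-butyldimethylsilyloxy)-9α-tigloyloxy-10αH-eremophil-11-en-8-one
Conditions: 23, Et3N, DMAP (cat.), CH2Cl2, 0 °C → rt
Reagents that add atoms: none
Why: DMAP-catalysed acylation with the configurationally stable E acid chloride esterifies the only free hydroxyl without disturbing the C9 configuration.

Step 15
Reactants: 24 3α-(tert-butyldimethylsilyloxy)-9α-tigloyloxy-10αH-eremophil-11-en-8-one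
Product: 25 3α-hydroxy-9α-tigloyloxy-10αH-eremophil-11-en-8-one
Conditions: HF·pyridine, pyridine–THF, 0 °C → rt
Reagents that add atoms: none
Why: Fluoride-driven cleavage of the secondary silyl ether in a weakly acidic, non-basic medium avoids enolisation at C7 and C9 and ester cleavage.

Step 16
Reactants: 25 3α-hydroxy-9α-tigloyloxy-10αH-eremophil-11-en-8-one; 26 senecioic acid (3-methylbut-2-enoic acid)
Product: 27 3α-senecioyloxy-9α-tigloyloxy-10αH-eremophil-11-en-8-one (target CNP0164025.1)
Conditions: 26, DCC, DMAP (cat.), CH2Cl2, 0 °C → rt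
Reagents that add atoms: none
Why: Steglich esterification of the equatorial C3 alcohol with the free acid avoids the vinylketene pathway of the acid chloride that would deconjugate the senecioate, and the near-neutral medium leaves the β,γ-unsaturated ketone in place.

Compound list
1 | 3-methylcyclohex-2-en-1-one | CC1=CC(=O)CCC1 | starting material
2 | 2-iodo-3-methylcyclohex-2-en-1-one | IC1=C(C)CCCC1=O | intermediate
3 | acrolein diethyl acetal | C=CC(OCC)OCC | starting material
4 | B-(3,3-diethoxypropyl)-9-BBN | CCOC(CCB1C2CCCC1CCC2)OCC | intermediate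
5 | 2-(3,3-diethoxypropyl)-3-methylcyclohex-2-en-1-one | CCOC(CCC1=C(C)CCCC1=O)OCC | intermediate
6 | 3-(2-methyl-6-oxocyclohex-1-en-1-yl)propanal | O=CCCC1=C(C)CCCC1=O | intermediate
7 | vinylmagnesium bromide | C=C[Mg]Br | starting material
8 | rac-2-(3-hydroxypent-4-en-1-yl)-3-methylcyclohex-2-en-1-one | C=CC(O)CCC1=C(C)CCCC1=O | intermediate
9 | (R)-2-(3-hydroxypent-4-en-1-yl)-3-methylcyclohex-2-en-1-one | C=C[C@H](O)CCC1=C(C)CCCC1=O | intermediate
10 | (R)-2-[3-(tert-butyldimethylsilyloxy)pent-4-en-1-yl]-3-methylcyclohex-2-en-1-one | C=C[C@H](O[Si](C)(C)C(C)(C)C)CCC1=C(C)CCCC1=O | intermediate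
11 | (3R,4R,5R,10R)-3-(tert-butyldimethylsilyloxy)-4,5-dimethyl-trans-decalin-9-one | C1C[C@]2(C)[C@@H](C)[C@H](O[Si](C)(C)C(C)(C)C)CC[C@H]2C(=O)C1 | intermediate
12 | 9-trimethylsilyloxy-8-ene derived from 11 (trimethylsilyl enol ether) | C1C[C@]2(C)[C@@H](C)[C@H](O[Si](C)(C)C(C)(C)C)CC[C@H]2C(O[Si](C)(C)C)=C1 | intermediate
13 | 3α-(tert-butyldimethylsilyloxy)-4β,5β-dimethyl-trans-decal-7-en-9-one (10α-H) | O=C1C=CC[C@]2(C)[C@@H](C)[C@H](O[Si](C)(C)C(C)(C)C)CC[C@@H]12 | intermediate
14 | isopropenylmagnesium bromide | C=C(C)[Mg]Br | starting material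
15 | 7α-isopropenyl-9-trimethylsilyloxy-8-ene (trimethylsilyl enol ether of 16) | C=C(C)[C@@H]1C[C@]2(C)[C@@H](C)[C@H](O[Si](C)(C)C(C)(C)C)CC[C@H]2C(O[Si](C)(C)C)=C1 | intermediate
16 | 3α-(tert-butyldimethylsilyloxy)-10αH-eremophil-11-en-9-one (7α-isopropenyl) | C=C(C)[C@@H]1C[C@]2(C)[C@@H](C)[C@H](O[Si](C)(C)C(C)(C)C)CC[C@H]2C(=O)C1 | intermediate
17 | C9 tosylhydrazone of 16 | C=C(C)[C@@H]1C[C@]2(C)[C@@H](C)[C@H](O[Si](C)(C)C(C)(C)C)CC[C@H]2C(=NNS(=O)(=O)c3ccc(C)cc3)C1 | intermediate
18 | 8-methylthio tosylhydrazone (C8 unassigned; present as its lithium salt) | C=C(C)[C@@H]1C[C@]2(C)[C@@H](C)[C@H](O[Si](C)(C)C(C)(C)C)CC[C@H]2C(=NNS(=O)(=O)c3ccc(C)cc3)C1SC | intermediate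
19 | C9 vinyllithium (9-lithio-8-methylthio-8-ene) | C=C(C)[C@@H]1C[C@]2(C)[C@@H](C)[C@H](O[Si](C)(C)C(C)(C)C)CC[C@H]2C([Li])=C1SC | intermediate
20 | 3α-(tert-butyldimethylsilyloxy)-8-methylthio-10αH-eremophila-8,11-diene | C=C(C)[C@@H]1C[C@]2(C)[C@@H](C)[C@H](O[Si](C)(C)C(C)(C)C)CC[C@H]2C=C1SC | intermediate
21 | 3α-(tert-butyldimethylsilyloxy)-10αH-eremophil-11-en-8-one (7α-isopropenyl) | C=C(C)[C@@H]1C[C@]2(C)[C@@H](C)[C@H](O[Si](C)(C)C(C)(C)C)CC[C@H]2CC1=O | intermediate
22 | 3α-(tert-butyldimethylsilyloxy)-9α-hydroxy-10αH-eremophil-11-en-8-one | C=C(C)[C@@H]1C[C@]2(C)[C@@H](C)[C@H](O[Si](C)(C)C(C)(C)C)CC[C@H]2[C@H](O)C1=O | intermediate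
23 | tigloyl chloride | C/C=C(\C)C(=O)Cl | starting material
24 | 3α-(tert-butyldimethylsilyloxy)-9α-tigloyloxy-10αH-eremophil-11-en-8-one | C=C(C)[C@@H]1C[C@]2(C)[C@@H](C)[C@H](O[Si](C)(C)C(C)(C)C)CC[C@H]2[C@H](OC(=O)/C(C)=C/C)C1=O | intermediate
25 | 3α-hydroxy-9α-tigloyloxy-10αH-eremophil-11-en-8-one | C=C(C)[C@@H]1C[C@]2(C)[C@@H](C)[C@H](O)CC[C@H]2[C@H](OC(=O)/C(C)=C/C)C1=O | intermediate
26 | senecioic acid | CC(C)=CC(=O)O | starting material
27 | (3R,4R,5R,7S,9S,10R)-3-senecioyloxy-9-tigloyloxyeremophil-11-en-8-one | C=C(C)[C@@H]1C[C@]2(C)[C@@H](C)[C@H](OC(=O)C=C(C)C)CC[C@H]2[C@H](OC(=O)/C(C)=C/C)C1=O | target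

Total step count: 16. Longest linear sequence: 16 steps (1 → 27); compounds 3, 7, 14, 23 and 26 are bought.

Steps most likely to fail

Step 7.
- What may go wrong: hydrogen-atom transfer to the monosubstituted, allylically oxygenated alkene may be slow. Plain hydrogenation of the vinyl group, or quenching of the C4 radical before ring closure, could then take over.
- Fallback: it sets out from 6 and returns at 11, bypassing 8–10, and makes the same C4 radical by decarboxylation instead of hydrogen-atom transfer.
- An Evans syn-aldol reaction of 6 with the dibutylboron enolate of commercial (S)-4-benzyl-3-propionyloxazolidin-2-one (Bu2BOTf, Et3N, CH2Cl2, −78 °C) gives the syn-aldol imide F1. Its C3 is set R by the auxiliary, so no resolution is needed.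
- TBSOTf and 2,6-lutidine give the silylated imide F2. LiOH/H2O2 at 0 °C removes the auxiliary to give the carboxylic acid F3.
- N-hydroxyphthalimide with DIC and DMAP gives the redox-active ester F4.
- Visible-light reduction (Ru(bpy)3(PF6)2, Hantzsch ester, iPr2NEt, CH2Cl2, blue LEDs) releases the C4 radical, which closes ring A as in step 7 to give 11.

Step 11.
- What may go wrong: the second metalation may be incomplete, the sulfenylated hydrazone anion may lose methanethiolate, or metalation may occur toward C10.
- Fallback: it sets out from 16 and returns at 21, replacing the hydrazone chemistry by the classical sulfenylation–reduction–elimination transposition.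
- LiN(iPr)2 followed by PhSSPh gives the 8-phenylthio ketone F5, and NaBH4 in MeOH gives the hydroxy sulfide F6; the C9 configuration is irrelevant.
- MsCl and Et3N give the mesylate F7. KOtBu in THF removes the sulfur-acidified C8–H to give the phenyl vinyl sulfide F8.
- HgCl2/CaCO3 hydrolysis as in step 12 then gives 21.

Step 13.
- What may go wrong: regiocontrol in the enolisation may be lost through removal of the allylic C7–H. This would lead to oxygenation at C7 or to migration of the isopropenyl double bond into conjugation.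
- Fallback: it sets out from 21 and returns at 24, skipping 22, and replaces enolate chemistry by the metal-free α-oxyacylation of ketones with N-methyl-O-acylhydroxylamine salts.
- Commercial tert-butyl N-hydroxy-N-methylcarbamate is acylated with 23 and Et3N to give the O-tigloyl carbamate F9.
- HCl in dioxane gives N-methyl-O-tigloylhydroxylamine hydrochloride F10.
- Warming 21 with this salt in DMSO forms the ene-hydroxylamine toward the less substituted C9, since tertiary carbons are not functionalised. Its [3,3]-sigmatropic shift should place the tigloyloxy group on the open α face, and hydrolysis of the imine gives 24 directly.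

Further compounds
F1 | step 7 | (S)-4-benzyl-3-[(2S,3R)-3-hydroxy-2-methyl-5-(2-methyl-6-oxocyclohex-1-en-1-yl)pentanoyl]oxazolidin-2-one | CC1=C(CC[C@@H](O)[C@H](C)C(=O)N2[C@@H](Cc3ccccc3)COC2=O)C(=O)CCC1
F2 | step 7 | tert-butyldimethylsilyl ether of F1 | CC1=C(CC[C@@H](O[Si](C)(C)C(C)(C)C)[C@H](C)C(=O)N2[C@@H](Cc3ccccc3)COC2=O)C(=O)CCC1
F3 | step 7 | (2S,3R)-3-(tert-butyldimethylsilyloxy)-2-methyl-5-(2-methyl-6-oxocyclohex-1-en-1-yl)pentanoic acid | CC1=C(CC[C@@H](O[Si](C)(C)C(C)(C)C)[C@H](C)C(=O)O)C(=O)CCC1
F4 | step 7 | N-hydroxyphthalimide ester of F3 | CC1=C(CC[C@@H](O[Si](C)(C)C(C)(C)C)[C@H](C)C(=O)ON2C(=O)c3ccccc3C2=O)C(=O)CCC1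
F5 | step 11 | 8-phenylthio derivative of 16 (C8 unassigned) | C=C(C)[C@@H]1C[C@]2(C)[C@@H](C)[C@H](O[Si](C)(C)C(C)(C)C)CC[C@H]2C(=O)C1Sc3ccccc3
F6 | step 11 | 9-hydroxy-8-phenylthio compound (C8 and C9 unassigned) | C=C(C)[C@@H]1C[C@]2(C)[C@@H](C)[C@H](O[Si](C)(C)C(C)(C)C)CC[C@H]2C(O)C1Sc3ccccc3
F7 | step 11 | 9-mesylate of F6 | C=C(C)[C@@H]1C[C@]2(C)[C@@H](C)[C@H](O[Si](C)(C)C(C)(C)C)CC[C@H]2C(OS(C)(=O)=O)C1Sc3ccccc3
F8 | step 11 | 3α-(tert-butyldimethylsilyloxy)-8-phenylthio-10αH-eremophila-8,11-diene | C=C(C)[C@@H]1C[C@]2(C)[C@@H](C)[C@H](O[Si](C)(C)C(C)(C)C)CC[C@H]2C=C1Sc3ccccc3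
F9 | step 13 | tert-butyl N-methyl-N-[(E)-2-methylbut-2-enoyloxy]carbamate | C/C=C(\C)C(=O)ON(C)C(=O)OC(C)(C)C
F10 | step 13 | N-methyl-O-[(E)-2-methylbut-2-enoyl]hydroxylamine hydrochloride | C/C=C(\C)C(=O)ONC.Cl
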